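Retrosynthesis: with both phenols unmasked last, ring C is cut at C4–C4a (decarboxylative arylation), then at O1–C2 (aryl ether) and at C3–C1' (conjugate arylation). Ring B is then cut at its boron handle, its prenyl group and its pyran ring.
Enabling feature: C4 is an unsubstituted methylene between the stereocentre C3 and C4a of ring A. One added carboxyl carbon on C4 turns C2–C3–C4 into a butyrolactone (C2 the OCH2, C3 the β carbon, C4 the α CH2). That carbon first makes C3 an acceptor for ring B and is later expelled as CO2, which places a radical on C4 beside the ring A iodide.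
Forward order: the pyran ring on ring B comes first (resorcinol plus prenal), then prenyl and boron by two directed lithiations. The lactone is attached at C3, opened and tied to ring A through O1–C2, and ring C is closed last.
Stereochemistry: the single stereocentre C3 (R) comes from the (R)-BINAP–rhodium 1,4-addition to furan-2(5H)-one. No later step acts on it.

Key step: step 11

Numbering and shorthand: isoflavan numbering is used for the target and the open-chain precursors of ring C (O1, C2, C3, C4, C4a to C8a, primed atoms for ring B). Chromene numbering is used for the ring B building blocks, whose C6, C7 and C8 become C1', C2' and C3'. ArB = 2,2-dimethyl-8-(3-methylbut-2-en-1-yl)-7-{[2-(trimethylsilyl)ethoxy]methoxy}-2H-chromen-6-yl; SEM = 2-(trimethylsilyl)ethoxymethyl; TIPS = triisopropylsilyl.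
Assumption: the facial sense of (R)-BINAP on furan-2(5H)-one is taken to follow that established for cyclic enones and six-membered unsaturated lactones, and is to be confirmed on 13 before material is carried on.

Step 1
Reactants: 1 resorcinol; 2 3-methylbut-2-enal
Product: 4 2,2-dimethyl-2H-chromen-7-ol, via ortho-quinone methide 3 (not isolated)
Conditions: ethylenediammonium diacetate (10 mol %), toluene, reflux, Dean–Stark, 1 in twofold excess
Reagents that add atoms: none
Why: Knoevenagel-type condensation at C4 of resorcinol, which is para to one hydroxyl and less crowded than C2, gives 3, whose oxa-6π electrocyclisation closes the pyran ring, a standard chromene annulation of resorcinols with enals in which the excess of 1 holds back a second annulation.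

Step 2
Reactants: 4 2,2-dimethyl-2H-chromen-7-ol
Product: 5 2,2-dimethyl-7-(SEM-oxy)-2H-chromene
Conditions: SEMCl, iPr2NEt, CH2Cl2, 0 °C → rt
Reagents that add atoms: 2-(trimethylsilyl)ethoxymethyl chloride, C[Si](C)(C)CCOCCl
Why: O-alkylation of a phenol with a chloromethyl ether is routine, and the acetal ether is at once stable to base, a director for both lithiations and cleavable by fluoride, so the end game needs no acid.

Step 3
Reactants: 5 2,2-dimethyl-7-(SEM-oxy)-2H-chromene; 6 1-bromo-3-methylbut-2-ene
Product: 8 2,2-dimethyl-8-(3-methylbut-2-en-1-yl)-7-(SEM-oxy)-2H-chromene, via 8-lithiochromene 7 (not isolated)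
Conditions: n-BuLi, THF, 0 °C; CuBr·SMe2 (10 mol %), 6, −78 °C → rt
Reagents that add atoms: none
Why: Directed ortho-metalation goes to C8, the site flanked by the ring oxygen and the acetal ether as in 1,3-dialkoxybenzenes, and the aryl nucleophile then displaces the primary allylic bromide at its unsubstituted carbon under copper catalysis.

Step 4
Reactants: 8 2,2-dimethyl-8-(3-methylbut-2-en-1-yl)-7-(SEM-oxy)-2H-chromene
Product: 11 (ArB)boronic acid, via 6-lithiochromene 9 (not isolated), via lithium triisopropoxyborate 10 (not isolated)
Conditions: n-BuLi, Et2O, 0 °C → rt; B(OiPr)3, −78 °C → rt; 1 M HCl to pH 6, 0 °C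
Reagents that add atoms: triisopropyl borate, CC(C)OB(OC(C)C)OC(C)C; water, O
Why: With C8 filled the acetal ether can guide lithium only to C6, a weakly coordinating solvent without diamine favours this chelation-controlled ring metalation over deprotonation of the benzylic allylic CH2, and borate trapping with mild hydrolysis is the standard directed-metalation route to arylboronic acids.

Step 5
Reactants: 11 (ArB)boronic acid; 12 furan-2(5H)-one
Product: 13 (4R)-4-ArB-dihydrofuran-2(3H)-one
Conditions: [Rh(OH)((R)-binap)]2 (2.5 mol %, preformed from [RhCl(C2H4)2]2, (R)-BINAP, aq KOH), 12 (3 equiv), 1,4-dioxane–H2O 10:1, 40 °C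
Reagents that add atoms: none
Why: In this Hayashi–Miyaura asymmetric 1,4-addition the aryl group passes from boron to rhodium and inserts into the butenolide on the alkene face left open by (R)-BINAP, the facial sense by which (S)-BINAP gives (S)-3-arylcyclohexanones and which reads R at the lactone β carbon (CH2O over aryl over CH2C=O), while the base-free hydroxo complex near room temperature and the excess of cheap acceptor keep protodeboronation of the electron-rich acid slow.

Step 6
Reactants: 13 (4R)-4-ArB-dihydrofuran-2(3H)-one
Product: 15 methyl (3R)-3-ArB-4-hydroxybutanoate, via potassium carboxylate 14 (not isolated)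
Conditions: KOH (1.05 equiv), MeOH–H2O, rt; evaporate to dryness; MeI, DMF, 0 °C → rt
Reagents that add atoms: potassium hydroxide, [K+].[OH-]; iodomethane, CI
Why: Saponification gives a carboxylate that cannot relactonise and SN2 methylation of that salt in a dipolar aprotic solvent fixes the open form without acid, a known way of opening butyrolactones, with 15 carried on at once without acidic silica and C3 untouched.

Step 7
Reactants: 16 4-iodoresorcinol
Product: 17 2-iodo-5-[(triisopropylsilyl)oxy]phenol
Conditions: TIPSCl (1.05 equiv), imidazole, CH2Cl2, 0 °C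
Reagents that add atoms: chlorotriisopropylsilane, CC(C)[Si](Cl)(C(C)C)C(C)C
Why: The bulky silyl chloride takes the open hydroxyl para to iodine and leaves the hydroxyl beside iodine free, the steric differentiation commonly used for monoprotection of 4-substituted resorcinols.

Step 8
Reactants: 15 methyl (3R)-3-ArB-4-hydroxybutanoate; 17 2-iodo-5-[(triisopropylsilyl)oxy]phenol
Product: 18 methyl (3R)-3-ArB-4-{2-iodo-5-[(triisopropylsilyl)oxy]phenoxy}butanoate
Conditions: PPh3, DIAD, THF, 0 °C → rt
Reagents that add atoms: none
Why: Mitsunobu etherification of a primary alcohol with an acidic ortho-iodophenol forms O1–C2 under neutral conditions at or below room temperature, where displacement of the oxyphosphonium group by phenoxide should outrun return to the lactone, and it acts one carbon away from C3.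

Step 9
Reactants: 18 methyl (3R)-3-ArB-4-{2-iodo-5-[(triisopropylsilyl)oxy]phenoxy}butanoate
Product: 20 (3R)-3-ArB-4-{2-iodo-5-[(triisopropylsilyl)oxy]phenoxy}butanoic acid, via trimethylstannyl ester 19 (not isolated)
Conditions: Me3SnOH (5 equiv), 1,2-dichloroethane, 70 °C; cold 0.1 M HCl wash
Reagents that add atoms: trimethyltin hydroxide, C[Sn](C)(C)O
Why: Trimethyltin hydroxide cleaves unhindered methyl esters under nearly neutral conditions through the stannyl ester, which spares the aryl silyl ether that aqueous hydroxide would endanger as well as the aryl iodide and the acetal.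

Step 10
Reactants: 20 (3R)-3-ArB-4-{2-iodo-5-[(triisopropylsilyl)oxy]phenoxy}butanoic acid
Product: 21 1,3-dioxoisoindolin-2-yl (3R)-3-ArB-4-{2-iodo-5-[(triisopropylsilyl)oxy]phenoxy}butanoate
Conditions: N-hydroxyphthalimide, DIC, DMAP (10 mol %), CH2Cl2, rt
Reagents that add atoms: N-hydroxyphthalimide, O=C1c2ccccc2C(=O)N1O
Why: Carbodiimide coupling of Steglich type between a primary carboxylic acid and N-hydroxyphthalimide is the standard preparation of redox-active esters and touches no other group of 20.

Step 11
Reactants: 21 1,3-dioxoisoindolin-2-yl (3R)-3-ArB-4-{2-iodo-5-[(triisopropylsilyl)oxy]phenoxy}butanoate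
Product: 22 (3R)-3-ArB-7-[(triisopropylsilyl)oxy]chromane
Conditions: NiBr2(dme) (20 mol %), 4,4'-di-tert-butyl-2,2'-bipyridine (24 mol %), Bu4NBr (0.1 M), DMA, RVC cathode, Zn anode, undivided cell, constant current, about 2.5 F/mol, rt, 21 fed by syringe pump (5 mM final)
Reagents that add atoms: none
Why: Nickel reduced at the cathode to the zerovalent state adds oxidatively to the C4a–I bond, and one electron passed to the phthalimide ester (from monovalent nickel or from the cathode) breaks its N–O bond, after which loss of CO2 leaves a primary radical at C4. The arylnickel centre of the same molecule, divalent before and trivalent after capture, traps this radical in a seven-membered nickelacycle (Ni, C4a, C8a, O1, C2, C3, C4), and C(sp3)–C(sp2) reductive elimination contracts it to the six-membered ring C, so the ring closes at the metal and not by radical attack on the arene. The closest known reaction type is the nickel-catalysed reductive and electroreductive decarboxylative arylation of primary alkyl N-hydroxyphthalimide esters with aryl iodides, flanked by ring-closing nickel reductive couplings of tethered aryl and alkyl electrophiles, and here the two partners simply share one molecule. No stereocentre is created, and C3, one carbon from the radical site and never deprotonated in this neutral medium, keeps its R configuration. The step needs ring closure to beat hydrogen abstraction, coupling between molecules and 1,2-shift of ring B, which the fast-inserting iodide tethered to the radical, a high nickel loading relative to the slowly fed substrate and high dilution should secure. Prenyl, chromene, acetal and silyl ether are inert at the mild potential and in the absence of acid.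

Step 12
Reactants: 22 (3R)-3-ArB-7-[(triisopropylsilyl)oxy]chromane
Product: 23 (3R)-3-[7-hydroxy-2,2-dimethyl-8-(3-methylbut-2-en-1-yl)-2H-chromen-6-yl]chroman-7-ol
Conditions: Bu4NF (6 equiv), THF–DMPU, 4 Å MS, argon, rt then 60 °C; AcOH quench
Reagents that add atoms: none
Why: Fluoride cleaves the aryl triisopropylsilyl ether at room temperature and on warming attacks the trimethylsilyl group of the acetal ether, which fragments to ethene, formaldehyde and the phenoxide, so both phenols are freed in one acid-free operation that leaves the ortho-prenylphenol, the chromene and C3 alone.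

Compound list
1 | resorcinol | Oc1cccc(O)c1 | starting material
2 | 3-methylbut-2-enal | CC(C)=CC=O | starting material
3 | 3-hydroxy-6-(3-methylbut-2-enylidene)cyclohexa-2,4-dien-1-one (ortho-quinone methide) | O=C1C=C(O)C=CC1=CC=C(C)C | intermediate
4 | 2,2-dimethyl-2H-chromen-7-ol | CC1(C)C=Cc2ccc(O)cc2O1 | intermediate
5 | 2,2-dimethyl-7-{[2-(trimethylsilyl)ethoxy]methoxy}-2H-chromene | CC1(C)C=Cc2ccc(OCOCC[Si](C)(C)C)cc2O1 | intermediate
6 | 1-bromo-3-methylbut-2-ene (prenyl bromide) | CC(C)=CCBr | starting material
7 | 8-lithio derivative of 5 | CC1(C)C=Cc2ccc(OCOCC[Si](C)(C)C)c([Li])c2O1 | intermediate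
8 | 2,2-dimethyl-8-(3-methylbut-2-en-1-yl)-7-{[2-(trimethylsilyl)ethoxy]methoxy}-2H-chromene | CC(C)=CCc1c(OCOCC[Si](C)(C)C)ccc2c1OC(C)(C)C=C2 | intermediate
9 | 6-lithio derivative of 8 (ArB–Li) | CC(C)=CCc1c(OCOCC[Si](C)(C)C)c([Li])cc2c1OC(C)(C)C=C2 | intermediate
10 | lithium (ArB)triisopropoxyborate | [Li+].CC(C)=CCc1c(OCOCC[Si](C)(C)C)c([B-](OC(C)C)(OC(C)C)OC(C)C)cc2c1OC(C)(C)C=C2 | intermediate
11 | (ArB)boronic acid | CC(C)=CCc1c(OCOCC[Si](C)(C)C)c(B(O)O)cc2c1OC(C)(C)C=C2 | intermediate
12 | furan-2(5H)-one | O=C1OCC=C1 | starting material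
13 | (4R)-4-ArB-dihydrofuran-2(3H)-one | CC(C)=CCc1c(OCOCC[Si](C)(C)C)c([C@@H]2COC(=O)C2)cc2c1OC(C)(C)C=C2 | intermediate
14 | potassium (3R)-3-ArB-4-hydroxybutanoate | [K+].CC(C)=CCc1c(OCOCC[Si](C)(C)C)c([C@@H](CC(=O)[O-])CO)cc2c1OC(C)(C)C=C2 | intermediate
15 | methyl (3R)-3-ArB-4-hydroxybutanoate | CC(C)=CCc1c(OCOCC[Si](C)(C)C)c([C@@H](CC(=O)OC)CO)cc2c1OC(C)(C)C=C2 | intermediate
16 | 4-iodoresorcinol | Oc1ccc(I)c(O)c1 | starting material
17 | 2-iodo-5-[(triisopropylsilyl)oxy]phenol | Oc1cc(O[Si](C(C)C)(C(C)C)C(C)C)ccc1I | intermediate
18 | methyl (3R)-3-ArB-4-{2-iodo-5-[(triisopropylsilyl)oxy]phenoxy}butanoate | CC(C)=CCc1c(OCOCC[Si](C)(C)C)c([C@@H](CC(=O)OC)COc3cc(O[Si](C(C)C)(C(C)C)C(C)C)ccc3I)cc2c1OC(C)(C)C=C2 | intermediate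
19 | trimethylstannyl (3R)-3-ArB-4-{2-iodo-5-[(triisopropylsilyl)oxy]phenoxy}butanoate | CC(C)=CCc1c(OCOCC[Si](C)(C)C)c([C@@H](CC(=O)O[Sn](C)(C)C)COc3cc(O[Si](C(C)C)(C(C)C)C(C)C)ccc3I)cc2c1OC(C)(C)C=C2 | intermediate
20 | (3R)-3-ArB-4-{2-iodo-5-[(triisopropylsilyl)oxy]phenoxy}butanoic acid | CC(C)=CCc1c(OCOCC[Si](C)(C)C)c([C@@H](CC(=O)O)COc3cc(O[Si](C(C)C)(C(C)C)C(C)C)ccc3I)cc2c1OC(C)(C)C=C2 | intermediate
21 | N-hydroxyphthalimide ester of 20 (precursor of the key step) | CC(C)=CCc1c(OCOCC[Si](C)(C)C)c([C@@H](CC(=O)ON3C(=O)c4ccccc4C3=O)COc3cc(O[Si](C(C)C)(C(C)C)C(C)C)ccc3I)cc2c1OC(C)(C)C=C2 | intermediate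
22 | (3R)-3-ArB-7-[(triisopropylsilyl)oxy]chromane (7-O-TIPS, 2'-O-SEM ether of the target) | CC(C)=CCc1c(OCOCC[Si](C)(C)C)c([C@@H]2COc3cc(O[Si](C(C)C)(C(C)C)C(C)C)ccc3C2)cc2c1OC(C)(C)C=C2 | intermediate
23 | (3R)-3-[7-hydroxy-2,2-dimethyl-8-(3-methylbut-2-en-1-yl)-2H-chromen-6-yl]chroman-7-ol | CC(C)=CCc1c(O)c([C@@H]2COc3cc(O)ccc3C2)cc2c1OC(C)(C)C=C2 | target

Total step count: 12. Longest linear sequence: 11 (steps 1 to 6 and 8 to 12). Step 7 is a one-step side branch.

Steps most likely to fail

Step 11. The phthalimide ester may be reduced before nickel has inserted into the aryl iodide of the same molecule. The free C4 radical would then abstract hydrogen, couple between molecules or undergo aryl shift instead of closing ring C. The fallback forms the same C4–C4a bond by a two-electron organometallic closure and sets out from 21.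
- Blue-light irradiation with LiI and catalytic PPh3 in acetone (decarboxylative iodination of redox-active esters) should give the primary alkyl iodide F1.
- Zinc dust with LiCl in THF at room temperature inserts into the alkyl–iodine bond well before it attacks the electron-rich aryl iodide, giving the alkylzinc iodide F2, which is not isolated.
- Pd(OAc)2 with SPhos then closes ring C by intramolecular Negishi coupling, and the route is rejoined at 22.

Step 5. Transfer of the crowded ortho-alkoxyaryl group to rhodium and its insertion into the sluggish butenolide may be slower than protodeboronation of the electron-rich boronic acid. The fallback separates bond formation from stereocontrol and sets out from 11.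
- Suzuki–Miyaura coupling with commercial 4-bromofuran-2(5H)-one (Pd(OAc)2, SPhos, K3PO4, THF–H2O, 40 °C) should give 4-ArB-furan-2(5H)-one F3.
- C3 is then set by hydride delivery through copper hydride catalysed asymmetric conjugate reduction (Cu(OAc)2·H2O, one enantiomer of p-tol-BINAP, polymethylhydrosiloxane, t-BuOH, toluene, 0 °C). This reaction is known for β-substituted butenolides and is selective for the electron-poor alkene.
- The ligand enantiomer is chosen in a trial run so that the R lactone results, and the route is rejoined at 13.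

Step 4. Butyllithium may deprotonate the benzylic allylic CH2 of the prenyl group instead of ring position C6, so that boron would end up on the side chain. The fallback replaces deprotonation by halogen–lithium exchange and sets out from 2.
- Condensation of 2 with commercial 4-bromoresorcinol under the conditions of step 1 should give 6-bromo-2,2-dimethyl-2H-chromen-7-ol F4.
- Pd(PPh3)4-catalysed O-alkylation with methyl 2-methylbut-3-en-2-yl carbonate in THF at 0 °C gives the 1,1-dimethylallyl ether F5.
- Aromatic Claisen rearrangement in toluene at about 100 °C moves the allyl unit with inversion to C8, the only free ortho position, giving 6-bromo-8-prenylchromen-7-ol F6.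
- SEMCl and iPr2NEt give the SEM-protected bromide F7.
- n-BuLi in THF at −78 °C effects bromine–lithium exchange, far faster than any deprotonation, and delivers aryllithium 9, where the route is rejoined.

Further compounds
F1 | step 11 | 6-[(2R)-1-iodo-3-{2-iodo-5-[(triisopropylsilyl)oxy]phenoxy}propan-2-yl]-2,2-dimethyl-8-(3-methylbut-2-en-1-yl)-7-(SEM-oxy)-2H-chromene | CC(C)=CCc1c(OCOCC[Si](C)(C)C)c([C@@H](CI)COc3cc(O[Si](C(C)C)(C(C)C)C(C)C)ccc3I)cc2c1OC(C)(C)C=C2
F2 | step 11 | alkylzinc iodide from F1 (zinc on C4) | CC(C)=CCc1c(OCOCC[Si](C)(C)C)c([C@@H](C[Zn]I)COc3cc(O[Si](C(C)C)(C(C)C)C(C)C)ccc3I)cc2c1OC(C)(C)C=C2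
F3 | step 5 | 4-ArB-furan-2(5H)-one | CC(C)=CCc1c(OCOCC[Si](C)(C)C)c(C2=CC(=O)OC2)cc2c1OC(C)(C)C=C2
F4 | step 4 | 6-bromo-2,2-dimethyl-2H-chromen-7-ol | CC1(C)C=Cc2cc(Br)c(O)cc2O1
F5 | step 4 | 6-bromo-2,2-dimethyl-7-[(2-methylbut-3-en-2-yl)oxy]-2H-chromene | CC1(C)C=Cc2cc(Br)c(OC(C)(C)C=C)cc2O1
F6 | step 4 | 6-bromo-2,2-dimethyl-8-(3-methylbut-2-en-1-yl)-2H-chromen-7-ol | CC(C)=CCc1c(O)c(Br)cc2c1OC(C)(C)C=C2
F7 | step 4 | 6-bromo-2,2-dimethyl-8-(3-methylbut-2-en-1-yl)-7-{[2-(trimethylsilyl)ethoxy]methoxy}-2H-chromene | CC(C)=CCc1c(OCOCC[Si](C)(C)C)c(Br)cc2c1OC(C)(C)C=C2
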